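Every monomer charged is still free, sits in chains, or has been lost to a side reaction, so the charge minus the two readings counts the loss. At 10.0 min that loss is 3.08 mM in the alpha run and 3.00 mM in the delta run. Both match the 3 mM of protic impurity charged, though the monomer charges differ, 6.7 mM against 15 mM. We read this as one monomer lost per protic impurity, which makes the impurity the limiting reagent of that loss. In delta the gap already reads 2.85 mM at 0.667 min, so the loss comes early.

the same everywhere: initiator 0.50 mM
- alpha: free monomer 0.0067 M; protic impurity 3 mM; run made earlier
- delta: free monomer 0.015 M; protic impurity 3 mM; run made earlier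
- flask: free monomer 0.010 M; protic impurity 3.00 mM; time 15 min

| run | time / min | monomer in chains / % | free monomer / % |
|---|---|---|---|
| alpha | 0.667 | 35 | 25 |
| alpha | 2.00 | 44 | 8 |
| alpha | 3.00 | 51 | 4 |
| alpha | 5.00 | 53 | 1 |
| alpha | 6.00 | 55 | 1 |
| alpha | 10.0 | 54 | 0 |
| delta | 0.667 | 54 | 27 |
| delta | 2.00 | 66 | 15 |
| delta | 3.00 | 67 | 11 |
| delta | 5.00 | 72 | 4 |
| delta | 6.00 | 75 | 8 |
| delta | 10.0 | 74 | 6 |

(each reading ± 2 percentage points)

1. average number of monomer units in a chain (chains begun, living or dead) at 15 min
2. part of the free monomer that has reacted at 15 min

- the average divides the monomer in chains by the number of chains begun, living and dead together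
- the earlier runs do not show the number of chains; that part of a forecast is a guess

The new flask therefore has 7.00 mM of chain budget B, the free monomer charged minus the protic impurity charged. Once B stands in chains, dividing it by the chains begun gives dp. The runs do not show that count, so we guess one chain per initiator, 0.50 mM, and get 14.0. At 10.0 min free monomer reads 0% in alpha and 6% in delta. The flask's charge lies between theirs, so we look for a remainder between those readings at 15 min.

The forecast gives dp 14 and c 99.5%, holding that “the impurity destroys monomer one-for-one”.

The flask gives dp 13.9 and c 98.3%, both inside the forecast's margins.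

    free monomer + initiator → living end + monomer in chains (k = 6.52 M⁻¹ s⁻¹)
    free monomer + living end → monomer in chains + living end, rate k2*[living end]*[free monomer] (k = 193 M⁻¹ s⁻¹)
    2 living end → dead end (k = 268 M⁻¹ s⁻¹)
    protic impurity + free monomer → quenched substrate (k = 29.7 M⁻¹ s⁻¹)

At 15 min the flask holds 6.83 mM of monomer in chains against B. The neighbour with 5.10 mM of protic impurity has a B of 4.90 mM and holds 48.3% of its charge in chains at 15 min. With 7.1% of its initiator left, B over the initiator consumed gives 10.5, and that neighbour shows 10.4. The flask itself is close to rest but not there, with its slowest mode at a half-life of 20.3 min. After 150 min monomer in chains reaches 6.98 mM against the 7.00 mM of B, dp barely moves to 14.0, and c stands at 99.8%.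

The numbers in the tables are calculated for an exercise; the scatter is artificial.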